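# The target by carbonyl ylide cycloaddition: a 17-step proposal

## Structural features

The target is a daucane sesquiterpenoid: a cyclopentane (ring A, C1–C5) trans-fused across C1–C5 to a cycloheptane (ring B, C1 and C5–C10). The numbering used here is: C1 the fusion carbon with the angular methyl, C2 and C3 CH2, C4 the tertiary carbinol carrying isopropyl, C5 the fusion CH, C6 the angelate carbinol, C7 CH2, C8 (methyl) and C9 the epoxide carbons, C10 the free secondary carbinol. All seven stereocentres (1S,4R,5S,6S,8R,9S,10S) are contiguous around the two rings. With the angular methyl taken as β, the C4 hydroxyl is β, while H-5, the C6 ester oxygen, the epoxide oxygen and the C10 hydroxyl are all α. The fragile groups are the (Z)-2-methylbut-2-enoate (isomerised to the tiglate or attacked by soft nucleophiles and strong bases), the trisubstituted epoxide beside a hydroxyl (acid, transannular opening), and the 1,3-dioxygenated C4/C6 pair, which in carbonyl-level intermediates can undergo retro-aldol cleavage or elimination. The real difficulty is ring B: five of its seven carbons are oxidised, the C10 oxygen must stand trans to the angular methyl on a neopentyl carbon (the face an external hydride does not deliver), and two secondary hydroxyls must be told apart at the end. The crowded C1/C5/C4 triad of ring A (quaternary carbon, methine, tetrasubstituted carbinol) is the second problem. The key step uses the fact that C6 and C9 both carry oxygen and are 1,4-related through C7–C8, while C10 is at the carbonyl level beside C1. The chain C9–C10–C1–C5–C6 is therefore the carbon frame of a six-membered carbonyl ylide with oxygen between C6 and C9, and C7–C8 with its methyl is a two-carbon alkene that can be added across the ylide termini.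

## Logic of the disconnections

30 ⇒ 29 ⇒ 27 + 28. The O–Si bond and then the C6–O (alkyl–oxygen) bond are cut. The ester is the most fragile group and the ring-forming step delivers the C6 oxygen on the β face, so esterification and inversion are combined and placed after all hydride, selenolate and peroxide chemistry. The gain is that 27 carries no unsaturated ester. The demand is an SN2 reaction at the hindered C6 that beats elimination and leaves the C10 hydroxyl alone.

27 ⇒ 26. The two C–O bonds of the epoxide are cut. Epoxide and C10 hydroxyl are syn, which is the signature of hydroxyl-directed oxygen transfer. Two stereocentres fall back to one alkene. The allylic 10α-hydroxyl has to outweigh the homoallylic 6β-hydroxyl as the directing group.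

26 ⇒ 23 (through 24 and 25) ⇒ 22. The C8=C9 alkene and the C10 hydroxyl are traced to a 9,10-epoxide, and its two C–O bonds are then cut. A hydride cannot place the C10 oxygen trans to the angular methyl, but an electrophilic oxygen delivered anti to that methyl can. The C10 centre thus reduces to the face selection of an alkene. The forward steps require nucleophilic opening at C9 and not at neopentyl C10, and a hydrogen at C8 syn to selenium.

22 ⇒ 20 (through 21) ⇒ 19. The C8–H bond and the C10 hydrazone are cut, which moves the alkene back into conjugation. This links the C9=C10 alkene to the enone that the ring-forming chemistry supplies and sets the C8 hydrogen by internal delivery. The gain is a conjugated enone with no C8 stereocentre. The demand is 1,2-hydride addition to C10 from the α face.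

19 ⇒ 17 (through 18). The C9–O bond of an oxygen bridge is restored and acetic acid is added back across C8=C9. Enone and C6 carbinol then both come from one bridged ether whose C6–O–C9 unit marks a carbonyl ylide cycloadduct. The forward reduction has to stop after C–O cleavage, and the elimination has to be the conjugating one.

17 ⇒ 14 + 15 (through 16). The C6–C7 and C8–C9 bonds are cut, together with the O–C9 bond of the bridge. These bonds join the five-carbon unit C9–C10–C1–C5–C6, oxygenated at both ends, to a two-carbon alkene. Ring B disappears completely: the tricyclic 17 becomes the monocyclic 14 and the commodity alkene 15. The three centres formed are transient or correctable; C1, C4 and C5 are inherited. The demands are those listed under the key step.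

14 ⇒ 13 ⇒ 12 ⇒ 10 (through 11). These are changes of oxidation level and a diazo transfer. An aldehyde cannot coexist with enolate chemistry, so the diazo group is installed first, on a methyl ketone that can enolise in one direction only. This avoids the carboxylic acid, the acid chloride and diazomethane. The demand is selective release of the primary silyl ether beside a diazoketone.

10 ⇒ 9 ⇒ 8 ⇒ 6 + 7. The acetyl group is traced to an isopropenyl group, then the Si–O bond and the C4–isopropyl bond are cut. The tertiary carbinol comes from a ketone and its configuration from the neighbouring C5 substituent. The demand is addition without enolisation, anti to that substituent.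

6 ⇒ 5 ⇒ 1 + 2 + 3 (through 4). The C1–C10 bond (conjugate addition) and the C5–C6 bond (aldol) are cut; both flank the C=C of 1, so one operation sets C1 by the catalyst and C5 by the substrate. A vinyl group would be the obvious carboxyl precursor at C1, but it is no larger than the methyl beside it and would need four steps and diazomethane to become the diazoketone. The extra methyl in 2 makes the group clearly larger than CH3 (better face differentiation of enolate 4) and a direct precursor of the acetyl group. The demands are enantioselective formation of the quaternary centre and trans-selective trapping.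

## Other disconnections considered

Alternative 1: Transannular epoxide opening. The cut is C1–C5. In the forward step BF3·OEt2 activates the 4,5-epoxide of the ten-membered silyl dienol ether A1 and the C1 terminus of the dienol ether attacks C5 across the ring, giving the bicyclic enone A2.
- In favour: both rings, the quaternary C1 and C5 arise in one step. A2 is the correctly configured counterpart of 19 (C6 oxygen already α), so no inversion at C6 is needed. On this point it is better than the chosen plan.
- Against: A1 is a stereodefined, heavily functionalised cyclodecadiene with three stereocentres and a defined enol ether geometry, and it needs a macrocyclisation. Lewis acid activation of a trisubstituted epoxide favours ionisation at the tertiary C4, whereas the step needs attack at secondary C5. Ring fusion and the C1 configuration depend on the reacting conformer of a flexible ring.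
- Comparison: structurally both plans pass through the same enone stage and face the same C10 problem afterwards (equal). Mechanistically the cationic closure works against the intrinsic regiochemistry of the epoxide, while the ylide addition follows its own polarity. In step economy the alternative saves the inversion after the key step but is expected to cost clearly more before it.

Alternative 2: Carbenoid C–H insertion. The cut is C4–C5. In the forward step Rh2(OAc)4 decomposes the α-diazo ester A3 and the C5 carbenoid inserts into the C4–H bond α to the silyloxy group, giving the cyclopentane A4.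
- In favour: insertion proceeds with retention, so the tetrasubstituted C4 carbinol comes stereospecifically from an easily made secondary carbinol. This is better than the face-selective addition of step 3. The C–H bond is activated by oxygen and the five-membered transition state is the favoured one.
- Against: only ring A is built; ring B and all its oxygenation remain. The quaternary C1 must be set in an acyclic precursor, which is harder than the conjugate addition of step 1. A carbenoid beside a quaternary carbon can also undergo 1,2-migration. The C5 ester may form as a mixture, although it can be equilibrated.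
- Comparison: the catalyst class is the same (equal in practicality). Structurally the alternative spends its key step on two centres that the chosen route sets by standard means. In step economy it is expected to be the longest of the four plans.

Alternative 3: Intramolecular Hosomi–Sakurai closure. The cut is C6–C7. In the forward step BF3·OEt2 activates the C6 aldehyde of the allylsilane A5 and the terminal C7 attacks it with loss of silicon from C9, giving the diol monosilyl ether A6.
- In favour: A6 already has the C10 oxygen α and protected, the C8=C9 alkene in place and the C6 hydroxyl free in the natural configuration. Directed epoxidation, acylation of the only free secondary hydroxyl and deprotection would finish the synthesis. After the key step this is clearly better than the chosen plan (about three steps against eight), and it avoids the late choice between the C6 and C10 hydroxyls.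
- Against: the difficulty moves into A5. The neopentyl C10 carbinol must be set α beside the quaternary C1 in an open chain. The α-silyl β-silyloxy unit at C9/C10 is prone to Peterson-type elimination. The β-hydroxy aldehyde with a free tertiary hydroxyl can undergo retro-aldol cleavage under Lewis acid. The C6 configuration arises in a seven-membered closure for which no reliable model exists, and protodesilylation competes.
- Comparison: structurally the alternative ends nearer to the target. Mechanistically it forms one C–C bond under Lewis acid, against two σ bonds and a ring under neutral conditions. In step economy it is shorter after and longer and less secure before the key step, so about equal overall.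

Key step: step 9

Assumption: in step 1 the antipode of the chiral NHC ligand is the one whose sense of induction gives the (3S) quaternary centre; which antipode that is must be fixed in the first run.

Remark on the key-step structures: checked centre by centre, 14 has C1, C4 and C5 as in 30, and 17 has the same three centres with C6 epimeric to 30 (inverted in step 16). No correction of these structures was needed. C8 of 17 is drawn with the acetoxy group exo; the endo isomer would serve equally. Hydrazone 20 is written without C=N geometry because both isomers converge.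

## Route

Step 1
Reactants: 1 3-methylcyclopent-2-en-1-one; 2 isopropenylmagnesium bromide (Et2O solution); 3 formaldehyde (monomer, from cracked paraformaldehyde)
Product: 5 (2S,3S)-2-(hydroxymethyl)-3-methyl-3-(prop-1-en-2-yl)cyclopentan-1-one, via bromomagnesium enolate 4 (not isolated)
Conditions: Cu(OTf)2 (3 mol%), chiral hydroxyalkyl imidazolinium salt (NHC precursor, 4 mol%), Et2O, −30 °C; then CH2O (g), −30 → 0 °C; aq NH4Cl
Reagents that add atoms: none
Why: Copper–NHC-catalysed asymmetric conjugate addition of a Grignard reagent to a β-substituted cyclic enone creates the quaternary C1 under ligand control; the regiodefined magnesium enolate is then hydroxymethylated (aldol) anti to the larger isopropenyl group, so that CH2OH ends cis to the methyl, which is also the more stable arrangement at this epimerisable centre.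

Step 2
Reactants: 5 (2S,3S)-2-(hydroxymethyl)-3-methyl-3-(prop-1-en-2-yl)cyclopentan-1-one
Product: 6 (2S,3S)-3-methyl-3-(prop-1-en-2-yl)-2-[(triethylsilyloxy)methyl]cyclopentan-1-one
Conditions: Et3SiCl, imidazole, CH2Cl2, 0 °C
Reagents that add atoms: chlorotriethylsilane, CC[Si](Cl)(CC)CC
Why: Silylation of the primary alcohol removes the retro-aldol and dehydration pathways of the β-hydroxy ketone and makes the C5 substituent bulky for the next step.

Step 3
Reactants: 6 (2S,3S)-3-methyl-3-(prop-1-en-2-yl)-2-[(triethylsilyloxy)methyl]cyclopentan-1-one; 7 isopropylmagnesium chloride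
Product: 8 (1R,2S,3S)-3-methyl-1-(propan-2-yl)-3-(prop-1-en-2-yl)-2-[(triethylsilyloxy)methyl]cyclopentan-1-ol
Conditions: anhydrous CeCl3, THF, −78 → 0 °C; aq NH4Cl
Reagents that add atoms: none
Why: CeCl3-promoted 1,2-addition suppresses enolisation and β-hydride reduction of the hindered ketone; the nucleophile enters anti to the adjacent CH2OSiEt3 group, so the C4 hydroxyl ends cis to it (4R).

Step 4
Reactants: 8 (1R,2S,3S)-3-methyl-1-(propan-2-yl)-3-(prop-1-en-2-yl)-2-[(triethylsilyloxy)methyl]cyclopentan-1-ol
Product: 9 triethyl{[(1R,2S,3S)-3-methyl-1-(propan-2-yl)-3-(prop-1-en-2-yl)-2-{[(triethylsilyl)oxy]methyl}cyclopentyl]oxy}silane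
Conditions: Et3SiOTf, 2,6-lutidine, CH2Cl2, 0 °C → rt
Reagents that add atoms: triethylsilyl trifluoromethanesulfonate, CC[Si](CC)(CC)OS(=O)(=O)C(F)(F)F
Why: The silyl triflate silylates the hindered tertiary alcohol; the two silyl ethers now differ strongly in lability (primary against shielded tertiary), which step 7 uses.

Step 5
Reactants: 9 triethyl{[(1R,2S,3S)-3-methyl-1-(propan-2-yl)-3-(prop-1-en-2-yl)-2-{[(triethylsilyl)oxy]methyl}cyclopentyl]oxy}silane
Product: 10 1-[(1S,2S,3R)-1-methyl-3-(propan-2-yl)-3-[(triethylsilyl)oxy]-2-{[(triethylsilyl)oxy]methyl}cyclopentyl]ethan-1-one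
Conditions: O3, CH2Cl2, −78 °C; Me2S, −78 °C → rt
Reagents that add atoms: ozone, [O-][O+]=O
Why: Ozonolysis of the only alkene, a 1,1-disubstituted one, gives the methyl ketone and thereby puts C10 and C9 in place in one step.

Step 6
Reactants: 10 1-[(1S,2S,3R)-1-methyl-3-(propan-2-yl)-3-[(triethylsilyl)oxy]-2-{[(triethylsilyl)oxy]methyl}cyclopentyl]ethan-1-one
Product: 12 2-diazo-1-[(1S,2S,3R)-1-methyl-3-(propan-2-yl)-3-[(triethylsilyl)oxy]-2-{[(triethylsilyl)oxy]methyl}cyclopentyl]ethan-1-one, via trifluoroacetyl diketone 11 (not isolated)
Conditions: LiN(SiMe3)2, THF, −78 °C; CF3CO2CH2CF3; aq NH4Cl; then p-ABSA, Et3N, MeCN, rt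
Reagents that add atoms: 4-acetamidobenzenesulfonyl azide, CC(=O)Nc1ccc(cc1)S(=O)(=O)N=[N+]=[N-]
Why: Detrifluoroacetylative diazo transfer (a deacylative Regitz transfer): the ketone can enolise only toward its methyl group because C1 is quaternary, Claisen trifluoroacetylation activates that carbon, and the sulfonyl azide then transfers N2 with loss of the trifluoroacetyl group; no diazomethane is needed.

Step 7
Reactants: 12 2-diazo-1-[(1S,2S,3R)-1-methyl-3-(propan-2-yl)-3-[(triethylsilyl)oxy]-2-{[(triethylsilyl)oxy]methyl}cyclopentyl]ethan-1-one
Product: 13 2-diazo-1-[(1S,2S,3R)-2-(hydroxymethyl)-1-methyl-3-(propan-2-yl)-3-[(triethylsilyl)oxy]cyclopentyl]ethan-1-one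
Conditions: Bu4NF (1.1 equiv), AcOH (1.1 equiv), THF, −20 → 0 °C
Reagents that add atoms: none
Why: Fluoride should cleave the unhindered primary silyl ether much faster than the tertiary one flanked by isopropyl and two ring carbons; the acetic acid buffer avoids both strong acid (diazoketone) and free alkoxide.

Step 8
Reactants: 13 2-diazo-1-[(1S,2S,3R)-2-(hydroxymethyl)-1-methyl-3-(propan-2-yl)-3-[(triethylsilyl)oxy]cyclopentyl]ethan-1-one
Product: 14 (1R,2S,5R)-2-(2-diazoacetyl)-2-methyl-5-(propan-2-yl)-5-[(triethylsilyl)oxy]cyclopentane-1-carbaldehyde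
Conditions: Dess–Martin periodinane, pyridine, CH2Cl2, 0 °C; used at once
Reagents that add atoms: none
Why: Buffered periodinane oxidation is neutral enough for a diazoketone and for the β-silyloxy aldehyde; C5 is not expected to epimerise, and the aldehyde trans to the isopropyl group is in any case the stable epimer.

Step 9
Reactants: 14 (1R,2S,5R)-2-(2-diazoacetyl)-2-methyl-5-(propan-2-yl)-5-[(triethylsilyl)oxy]cyclopentane-1-carbaldehyde; 15 isopropenyl acetate
Product: 17 8β-acetoxy-6β,9β-epoxy-4β-(triethylsilyloxy)daucan-10-one (oxygen bridge C6–O–C9 on the β face, acetoxy exo, trans ring fusion), via carbonyl ylide 16 (not isolated)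
Conditions: Rh2(OAc)4 (2 mol%), 15 (20 equiv), CH2Cl2, 40 °C, slow addition of 14
Reagents that add atoms: none
Why: Rh2(OAc)4 expels N2 from 14 to give a catalyst-bound carbene at C9, which is captured by a lone pair of the C6 aldehyde oxygen; this O–C9 bond closes the six-membered oxygen ring (O, C6, C5, C1, C10, C9) and gives ylide 16, trans-fused to ring A because the two arms are trans on the cyclopentane. The ylide then adds as a 1,3-dipole across the C=C of 15 in a concerted, suprafacial cycloaddition that forms C6–C7 and C8–C9 and so closes the seven-membered carbocycle from five ylide carbons and two alkene carbons; the closest known reaction type is the tandem cyclisation–cycloaddition of 1-diazo-2,5-dicarbonyl compounds to 8-oxabicyclo[3.2.1]octan-2-ones. Regiochemistry follows the polarity of the partners: with an electron-rich alkene the dipole LUMO and alkene HOMO dominate, the largest coefficients lie on the oxocarbenium-like C6 and on the CH2 of 15, so CH2 bonds to C6 and the acetoxy carbon to C9, which puts the methyl on C8. Facial selectivity is set by the angular C1 methyl, which is pseudo-axial and 1,3 to both termini, so the alkene should approach from the α face; this fixes C6 and C9 with the oxygen bridge β (C6 is corrected in step 16, the C9–O bond is cut in step 10). C8 is set by the exo or endo placement of the acetoxy group and is erased in step 10. The step needs chemoselective ylide formation over C–H insertion and carbene dimerisation; the six-membered reach of the aldehyde oxygen, the trans-1,3 placement of the C4 silyl ether oxygen (which cannot reach C9), slow addition and the large excess of 15 secure it. C1, C4 and C5 are not touched under these neutral aprotic conditions.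

Step 10
Reactants: 17 8β-acetoxy-6β,9β-epoxy-4β-(triethylsilyloxy)daucan-10-one
Product: 19 6β-hydroxy-4β-(triethylsilyloxy)dauc-8-en-10-one, via β-acetoxy ketone 18 (not isolated)
Conditions: SmI2 (2.5 equiv), THF/MeOH, −78 °C; air; then DBU, 0 °C → rt
Reagents that add atoms: none
Why: SmI2 reduces the ketone to a ketyl that expels the α-oxygen at C9 (reductive cleavage of an α-alkoxy ketone) and methanol protonates the enolate; DBU then removes the β-acetate by E1cB elimination to the conjugated C8=C9 enone, erasing C8 and releasing the C6 hydroxyl (β).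

Step 11
Reactants: 19 6β-hydroxy-4β-(triethylsilyloxy)dauc-8-en-10-one
Product: 20 6β-hydroxy-4β-(triethylsilyloxy)dauc-8-en-10-one 4-methylbenzenesulfonylhydrazone
Conditions: TsNHNH2, AcOH (cat.), MeOH, 50 °C
Reagents that add atoms: 4-methylbenzenesulfonohydrazide, Cc1ccc(cc1)S(=O)(=O)NN
Why: Acid-catalysed condensation at the enone carbonyl; aza-Michael addition to the β,β-disubstituted enone is slow and the shielded tertiary silyl ether tolerates the weak acid.

Step 12
Reactants: 20 6β-hydroxy-4β-(triethylsilyloxy)dauc-8-en-10-one 4-methylbenzenesulfonylhydrazone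
Product: 22 4β-(triethylsilyloxy)-8βH-dauc-9-en-6β-ol (8α-methyl), via allylic diazene 21 (not isolated)
Conditions: catecholborane (3 equiv), CHCl3, 0 °C; NaOAc·3H2O, 60 °C
Reagents that add atoms: none
Why: Alkene-transposing reduction of an enone tosylhydrazone: hydride adds 1,2 to C10 anti to the angular methyl, acetate releases sulfinate, and diazene 21 loses N2 in a retro-ene step that hands its hydrogen to the β face of C8 while the alkene moves to C9=C10, which sets C8 (H β, methyl α).

Step 13
Reactants: 22 4β-(triethylsilyloxy)-8βH-dauc-9-en-6β-ol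
Product: 23 9α,10α-epoxy-4β-(triethylsilyloxy)-8βH-daucan-6β-ol
Conditions: mCPBA, CH2Cl2, 0 °C
Reagents that add atoms: 3-chloroperbenzoic acid, OOC(=O)c1cccc(Cl)c1
Why: Prilezhaev epoxidation of the cis-disubstituted alkene anti to the pseudo-axial C1 methyl on the adjacent quaternary carbon; this places the C10 oxygen on the α face.

Step 14
Reactants: 23 9α,10α-epoxy-4β-(triethylsilyloxy)-8βH-daucan-6β-ol
Product: 26 4β-(triethylsilyloxy)dauc-8-ene-6β,10α-diol, via hydroxy selenide 24 (not isolated), via selenoxide 25 (not isolated)
Conditions: (PhSe)2, NaBH4, EtOH, 78 °C; then THF, 30% H2O2, 0 °C → rt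
Reagents that add atoms: none
Why: Epoxide-to-allylic-alcohol conversion through a selenide: the selenolate opens the epoxide with inversion at C9, since C10 is neopentyl, and the selenoxide then undergoes syn elimination with the β hydrogen at C8, away from the carbinol carbon, so that C10 keeps its α hydroxyl and the alkene returns to C8=C9.

Step 15
Reactants: 26 4β-(triethylsilyloxy)dauc-8-ene-6β,10α-diol
Product: 27 8α,9α-epoxy-4β-(triethylsilyloxy)daucane-6β,10α-diol
Conditions: VO(acac)2 (5 mol%), t-BuOOH (decane), CH2Cl2, 0 °C → rt
Reagents that add atoms: tert-butyl hydroperoxide, CC(C)(C)OO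
Why: Vanadium-catalysed hydroxyl-directed epoxidation: the allylic 10α-hydroxyl binds the metal peroxide and delivers oxygen to the same face, which in a seven-membered allylic alcohol gives the syn epoxy alcohol and sets C8 and C9; allylic direction is much stronger than that of the homoallylic 6β-hydroxyl.

Step 16
Reactants: 27 8α,9α-epoxy-4β-(triethylsilyloxy)daucane-6β,10α-diol; 28 angelic acid ((2Z)-2-methylbut-2-enoic acid)
Product: 29 8α,9α-epoxy-10α-hydroxy-4β-(triethylsilyloxy)daucan-6α-yl (2Z)-2-methylbut-2-enoate
Conditions: PPh3, DIAD, toluene, 0 → 40 °C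
Reagents that add atoms: none
Why: Mitsunobu esterification: the carboxylate displaces the C6 oxyphosphonium group by SN2 with inversion, giving the 6α ester; the neopentyl C10 hydroxyl beside the quaternary C1 should not be activated, and the acid reacts as a nucleophile without acyl activation, so the (Z) geometry is kept.

Step 17
Reactants: 29 8α,9α-epoxy-10α-hydroxy-4β-(triethylsilyloxy)daucan-6α-yl (2Z)-2-methylbut-2-enoate
Product: 30 (1S,4R,5S,6S,8R,9S,10S)-8α,9α-epoxy-4β,10α-dihydroxydaucan-6α-yl (2Z)-2-methylbut-2-enoate
Conditions: Bu4NF, AcOH, THF, 0 °C → rt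
Reagents that add atoms: none
Why: Fluoride removes the tertiary silyl ether; buffering keeps the medium near neutral, so the angelate is not isomerised and the epoxide is not opened by a neighbouring hydroxyl.

## Compound list

1 | 3-methylcyclopent-2-en-1-one | CC1=CC(=O)CC1 | starting material
2 | isopropenylmagnesium bromide | CC(=C)[Mg]Br | starting material
3 | formaldehyde | C=O | starting material
4 | bromomagnesium (3S)-3-methyl-3-(prop-1-en-2-yl)cyclopent-1-en-1-olate | CC(=C)[C@@]1(C)CCC(O[Mg]Br)=C1 | intermediate (not isolated)
5 | (2S,3S)-2-(hydroxymethyl)-3-methyl-3-(prop-1-en-2-yl)cyclopentan-1-one | OC[C@H]1C(=O)CC[C@]1(C)C(C)=C | intermediate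
6 | (2S,3S)-3-methyl-3-(prop-1-en-2-yl)-2-[(triethylsilyloxy)methyl]cyclopentan-1-one | CC[Si](CC)(CC)OC[C@H]1C(=O)CC[C@]1(C)C(C)=C | intermediate
7 | isopropylmagnesium chloride | CC(C)[Mg]Cl | starting material
8 | (1R,2S,3S)-3-methyl-1-(propan-2-yl)-3-(prop-1-en-2-yl)-2-[(triethylsilyloxy)methyl]cyclopentan-1-ol | CC[Si](CC)(CC)OC[C@H]1[C@](O)(C(C)C)CC[C@]1(C)C(C)=C | intermediate
9 | triethyl{[(1R,2S,3S)-3-methyl-1-(propan-2-yl)-3-(prop-1-en-2-yl)-2-{[(triethylsilyl)oxy]methyl}cyclopentyl]oxy}silane | CC[Si](CC)(CC)OC[C@H]1[C@](O[Si](CC)(CC)CC)(C(C)C)CC[C@]1(C)C(C)=C | intermediate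
10 | 1-[(1S,2S,3R)-1-methyl-3-(propan-2-yl)-3-[(triethylsilyl)oxy]-2-{[(triethylsilyl)oxy]methyl}cyclopentyl]ethan-1-one | CC[Si](CC)(CC)OC[C@H]1[C@](O[Si](CC)(CC)CC)(C(C)C)CC[C@]1(C)C(C)=O | intermediate
11 | 4,4,4-trifluoro-1-[(1S,2S,3R)-1-methyl-3-(propan-2-yl)-3-[(triethylsilyl)oxy]-2-{[(triethylsilyl)oxy]methyl}cyclopentyl]butane-1,3-dione | CC[Si](CC)(CC)OC[C@H]1[C@](O[Si](CC)(CC)CC)(C(C)C)CC[C@]1(C)C(=O)CC(=O)C(F)(F)F | intermediate (not isolated)
12 | 2-diazo-1-[(1S,2S,3R)-1-methyl-3-(propan-2-yl)-3-[(triethylsilyl)oxy]-2-{[(triethylsilyl)oxy]methyl}cyclopentyl]ethan-1-one | CC[Si](CC)(CC)OC[C@H]1[C@](O[Si](CC)(CC)CC)(C(C)C)CC[C@]1(C)C(=O)C=[N+]=[N-] | intermediate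
13 | 2-diazo-1-[(1S,2S,3R)-2-(hydroxymethyl)-1-methyl-3-(propan-2-yl)-3-[(triethylsilyl)oxy]cyclopentyl]ethan-1-one | OC[C@H]1[C@](O[Si](CC)(CC)CC)(C(C)C)CC[C@]1(C)C(=O)C=[N+]=[N-] | intermediate
14 | (1R,2S,5R)-2-(2-diazoacetyl)-2-methyl-5-(propan-2-yl)-5-[(triethylsilyl)oxy]cyclopentane-1-carbaldehyde | O=C[C@H]1[C@](O[Si](CC)(CC)CC)(C(C)C)CC[C@]1(C)C(=O)C=[N+]=[N-] | intermediate
15 | isopropenyl acetate | CC(=C)OC(C)=O | starting material
16 | six-membered carbonyl ylide, trans-fused to ring A (C6=O+–C9−, C10 ketone) | O=C1[CH-][O+]=C[C@H]2[C@](O[Si](CC)(CC)CC)(C(C)C)CC[C@]12C | intermediate (not isolated)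
17 | 8β-acetoxy-6β,9β-epoxy-4β-(triethylsilyloxy)daucan-10-one | O1[C@@H]2C[C@](C)(OC(C)=O)[C@H]1C(=O)[C@@]3(C)CC[C@@](O[Si](CC)(CC)CC)(C(C)C)[C@H]23 | intermediate
18 | 8β-acetoxy-6β-hydroxy-4β-(triethylsilyloxy)daucan-10-one | O[C@@H]1C[C@](C)(OC(C)=O)CC(=O)[C@@]2(C)CC[C@@](O[Si](CC)(CC)CC)(C(C)C)[C@H]12 | intermediate (not isolated)
19 | 6β-hydroxy-4β-(triethylsilyloxy)dauc-8-en-10-one | O[C@@H]1CC(C)=CC(=O)[C@@]2(C)CC[C@@](O[Si](CC)(CC)CC)(C(C)C)[C@H]12 | intermediate
20 | 6β-hydroxy-4β-(triethylsilyloxy)dauc-8-en-10-one 4-methylbenzenesulfonylhydrazone | O[C@@H]1CC(C)=CC(=NNS(=O)(=O)c3ccc(C)cc3)[C@@]2(C)CC[C@@](O[Si](CC)(CC)CC)(C(C)C)[C@H]12 | intermediate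
21 | 10β-diazenyl-4β-(triethylsilyloxy)dauc-8-en-6β-ol | O[C@@H]1CC(C)=C[C@H](N=N)[C@@]2(C)CC[C@@](O[Si](CC)(CC)CC)(C(C)C)[C@H]12 | intermediate (not isolated)
22 | 4β-(triethylsilyloxy)-8βH-dauc-9-en-6β-ol (8α-methyl) | O[C@@H]1C[C@@H](C)C=C[C@@]2(C)CC[C@@](O[Si](CC)(CC)CC)(C(C)C)[C@H]12 | intermediate
23 | 9α,10α-epoxy-4β-(triethylsilyloxy)-8βH-daucan-6β-ol | O[C@@H]1C[C@@H](C)[C@H]3O[C@H]3[C@@]2(C)CC[C@@](O[Si](CC)(CC)CC)(C(C)C)[C@H]12 | intermediate
24 | 9β-(phenylselanyl)-4β-(triethylsilyloxy)-8βH-daucane-6β,10α-diol | O[C@@H]1C[C@@H](C)[C@H]([Se]c3ccccc3)[C@@H](O)[C@@]2(C)CC[C@@](O[Si](CC)(CC)CC)(C(C)C)[C@H]12 | intermediate (not isolated)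
25 | 9β-(phenylseleninyl)-4β-(triethylsilyloxy)-8βH-daucane-6β,10α-diol | O[C@@H]1C[C@@H](C)[C@H]([Se](=O)c3ccccc3)[C@@H](O)[C@@]2(C)CC[C@@](O[Si](CC)(CC)CC)(C(C)C)[C@H]12 | intermediate (not isolated)
26 | 4β-(triethylsilyloxy)dauc-8-ene-6β,10α-diol | O[C@@H]1CC(C)=C[C@@H](O)[C@@]2(C)CC[C@@](O[Si](CC)(CC)CC)(C(C)C)[C@H]12 | intermediate
27 | 8α,9α-epoxy-4β-(triethylsilyloxy)daucane-6β,10α-diol | O[C@@H]1C[C@@]2(C)O[C@H]2[C@@H](O)[C@@]3(C)CC[C@@](O[Si](CC)(CC)CC)(C(C)C)[C@H]13 | intermediate
28 | angelic acid, (2Z)-2-methylbut-2-enoic acid | C/C=C(/C)C(O)=O | starting material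
29 | 8α,9α-epoxy-10α-hydroxy-4β-(triethylsilyloxy)daucan-6α-yl (2Z)-2-methylbut-2-enoate | C/C=C(/C)C(=O)O[C@H]1C[C@@]2(C)O[C@H]2[C@@H](O)[C@@]3(C)CC[C@@](O[Si](CC)(CC)CC)(C(C)C)[C@H]13 | intermediate
30 | (1S,4R,5S,6S,8R,9S,10S)-8α,9α-epoxy-4β,10α-dihydroxydaucan-6α-yl (2Z)-2-methylbut-2-enoate | C/C=C(/C)C(=O)O[C@H]1C[C@@]2(C)O[C@H]2[C@@H](O)[C@@]2(C)CC[C@@](O)(C(C)C)[C@H]12 | target

## Step count and least certain steps

Total: 17 steps. Longest linear sequence: 17 steps from 1; the route is fully linear, and 2, 3, 7, 15 and 28 are commercial and enter directly.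

**Step 9 (key step).** The most likely failure is slow capture of ylide 16 by the only weakly nucleophilic enol ester, so that carbene dimerisation, ylide collapse or C–H insertion take over. The second risk is loss of facial selectivity through approach syn to the angular methyl; that would give the C6 epimer with the natural configuration, which would then be esterified without inversion.

Fallback (sets out from 10, returns at 19): ring B is closed by olefin metathesis instead.
- The lithium enolate of 10 is aminomethylated with dimethylmethyleneiminium iodide to the Mannich base F1.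
- mCPBA gives the amine N-oxide F2, which undergoes Cope elimination to the vinyl ketone F3.
- Buffered Bu4NF removes the primary silyl group (primary alcohol F4), and Dess–Martin periodinane gives the aldehyde F5.
- 2-Methylallylboronic acid pinacol ester adds to the aldehyde only and gives the homoallylic alcohol F6. The 6β epimer is the one written; the 6α epimer would make step 16 a plain esterification.
- Ring-closing metathesis of F6 with the second-generation Hoveyda–Grubbs catalyst (toluene, 80 °C, ethene swept out) forms C8=C9 and gives 19.

**Step 1.** The likely failures are erosion of enantioselectivity with an α-branched alkenyl Grignard reagent on a five-membered enone, and over-reaction of the magnesium enolate with formaldehyde together with incomplete trans selectivity.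

Fallback (sets out from 1, returns at 5): the nucleophile is changed to an alkenylalane and the aldol to a Lewis acid process. Isopropenyl(dimethyl)alane (from 2-bromopropene, t-BuLi and Me2AlCl) is added with copper thiophene-2-carboxylate (CuTC) and a chiral phosphinamine ligand. The aluminium enolate is silylated in the same flask with Me3SiOTf to the silyl enol ether F7. A Mukaiyama aldol reaction of F7 with aqueous formaldehyde and Sc(OTf)3 in THF then gives 5, with the chance to equilibrate C5 under the reaction conditions.

**Step 12.** The likely failures are sluggish 1,2-hydride delivery to the hindered C10=N, competing conjugate reduction, and delivery from the wrong face. The last would put the C8 hydrogen on the α face and block the syn elimination of step 14.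

Fallback (sets out from 19, returns at 22): C8 is set by directed hydrogenation and the alkene is made by a Shapiro reaction. With [Ir(cod)(PCy3)(py)]PF6 and H2 in CH2Cl2 the 6β-hydroxyl binds iridium and both hydrogens enter C8=C9 from the β face, giving the saturated ketone F8 (8α-methyl). F8 condenses with TsNHNH2 more easily than the enone and gives the tosylhydrazone F9. n-BuLi (4 equiv, THF, −78 → 0 °C, then H2O) can deprotonate only at C9 and gives 22.

**Step 16.** The likely failures are elimination of the activated C6 oxygen toward C7, or no substitution because the β face at C6 is shielded by the C4 silyl ether and the angular methyl. Partial isomerisation of the angelate is a further risk.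

Fallback (sets out from 23, ends at 30): C6 is inverted by oxidation and hydroxyl-directed reduction before the selenium chemistry, and the ester is introduced last by acylation.
- Bu4NF frees the tertiary alcohol (epoxy diol F10).
- Dess–Martin periodinane oxidises the only secondary alcohol (β-hydroxy ketone F11).
- Me4NBH(OAc)3 in MeCN/AcOH at −20 °C (Evans–Saksena reduction) delivers hydride from the C4 alkoxyborohydride to the β face of C6 and gives the anti-1,3-diol F12 (6α-hydroxyl).
- The selenide sequence of step 14 leads through the hydroxy selenide F13 and the selenoxide F14 to the allylic triol F15.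
- VO(acac)2/t-BuOOH, now directed to the α face by both the allylic and the homoallylic hydroxyl, gives the epoxy triol F16.
- Yamaguchi esterification (28, 2,4,6-trichlorobenzoyl chloride, Et3N, then toluene, 80 °C) at the less shielded C6 hydroxyl gives 30.

## Further compounds

F1 | step 9 | 3-(dimethylamino)-1-[(1S,2S,3R)-1-methyl-3-(propan-2-yl)-3-[(triethylsilyl)oxy]-2-{[(triethylsilyl)oxy]methyl}cyclopentyl]propan-1-one | CC[Si](CC)(CC)OC[C@H]1[C@](O[Si](CC)(CC)CC)(C(C)C)CC[C@]1(C)C(=O)CCN(C)C
F2 | step 9 | N-oxide of F1 | CC[Si](CC)(CC)OC[C@H]1[C@](O[Si](CC)(CC)CC)(C(C)C)CC[C@]1(C)C(=O)CC[N+](C)(C)[O-]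
F3 | step 9 | 1-[(1S,2S,3R)-1-methyl-3-(propan-2-yl)-3-[(triethylsilyl)oxy]-2-{[(triethylsilyl)oxy]methyl}cyclopentyl]prop-2-en-1-one | CC[Si](CC)(CC)OC[C@H]1[C@](O[Si](CC)(CC)CC)(C(C)C)CC[C@]1(C)C(=O)C=C
F4 | step 9 | 1-[(1S,2S,3R)-2-(hydroxymethyl)-1-methyl-3-(propan-2-yl)-3-[(triethylsilyl)oxy]cyclopentyl]prop-2-en-1-one | OC[C@H]1[C@](O[Si](CC)(CC)CC)(C(C)C)CC[C@]1(C)C(=O)C=C
F5 | step 9 | (1R,2S,5R)-2-acryloyl-2-methyl-5-(propan-2-yl)-5-[(triethylsilyl)oxy]cyclopentane-1-carbaldehyde | O=C[C@H]1[C@](O[Si](CC)(CC)CC)(C(C)C)CC[C@]1(C)C(=O)C=C
F6 | step 9 | homoallylic alcohol from 2-methylallylation of F5 (6β-hydroxyl, acryloyl group at C1) | C=C(C)C[C@@H](O)[C@H]1[C@](O[Si](CC)(CC)CC)(C(C)C)CC[C@]1(C)C(=O)C=C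
F7 | step 1 | trimethyl{[(3S)-3-methyl-3-(prop-1-en-2-yl)cyclopent-1-en-1-yl]oxy}silane | C[Si](C)(C)OC1=C[C@@](C)(C(C)=C)CC1
F8 | step 12 | 6β-hydroxy-4β-(triethylsilyloxy)-8βH-daucan-10-one | O[C@@H]1C[C@@H](C)CC(=O)[C@@]2(C)CC[C@@](O[Si](CC)(CC)CC)(C(C)C)[C@H]12
F9 | step 12 | 4-methylbenzenesulfonylhydrazone of F8 | O[C@@H]1C[C@@H](C)CC(=NNS(=O)(=O)c3ccc(C)cc3)[C@@]2(C)CC[C@@](O[Si](CC)(CC)CC)(C(C)C)[C@H]12
F10 | step 16 | 9α,10α-epoxy-8βH-daucane-4β,6β-diol | O[C@@H]1C[C@@H](C)[C@H]3O[C@H]3[C@@]2(C)CC[C@@](O)(C(C)C)[C@H]12
F11 | step 16 | 9α,10α-epoxy-4β-hydroxy-8βH-daucan-6-one | O=C1C[C@@H](C)[C@H]3O[C@H]3[C@@]2(C)CC[C@@](O)(C(C)C)[C@H]12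
F12 | step 16 | 9α,10α-epoxy-8βH-daucane-4β,6α-diol | O[C@H]1C[C@@H](C)[C@H]3O[C@H]3[C@@]2(C)CC[C@@](O)(C(C)C)[C@H]12
F13 | step 16 | 9β-(phenylselanyl)-8βH-daucane-4β,6α,10α-triol | O[C@H]1C[C@@H](C)[C@H]([Se]c3ccccc3)[C@@H](O)[C@@]2(C)CC[C@@](O)(C(C)C)[C@H]12
F14 | step 16 | 9β-(phenylseleninyl)-8βH-daucane-4β,6α,10α-triol | O[C@H]1C[C@@H](C)[C@H]([Se](=O)c3ccccc3)[C@@H](O)[C@@]2(C)CC[C@@](O)(C(C)C)[C@H]12
F15 | step 16 | dauc-8-ene-4β,6α,10α-triol | O[C@H]1CC(C)=C[C@@H](O)[C@@]2(C)CC[C@@](O)(C(C)C)[C@H]12
F16 | step 16 | 8α,9α-epoxydaucane-4β,6α,10α-triol | O[C@H]1C[C@@]2(C)O[C@H]2[C@@H](O)[C@@]3(C)CC[C@@](O)(C(C)C)[C@H]13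
A1 | alternative 1 | ten-membered 4,5-epoxide with C10 silyl dienol ether and C6 silyl ether | CC(C)(C)[Si](C)(C)O[C@H]1C/C(C)=C\C(O[Si](C)(C)C(C)(C)C)=C(C)\CC[C@]2(C(C)C)O[C@H]12
A2 | alternative 1 | 6α-(tert-butyldimethylsilyloxy)-4β-hydroxydauc-8-en-10-one | CC(C)(C)[Si](C)(C)O[C@H]1CC(C)=CC(=O)[C@@]2(C)CC[C@@](O)(C(C)C)[C@H]12
A3 | alternative 2 | acyclic α-diazo ester with C1 quaternary centre and C4 silyloxy methine | CCOC(=O)C(=[N+]=[N-])[C@@](C)(/C=C/C)CC[C@@H](O[Si](C)(C)C(C)(C)C)C(C)C
A4 | alternative 2 | cyclopentane with C4 tertiary silyl ether, C5 ester and C1 propenyl | CCOC(=O)[C@H]1[C@](O[Si](C)(C)C(C)(C)C)(C(C)C)CC[C@]1(C)/C=C/C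
A5 | alternative 3 | cyclopentane aldehyde with C10 silyloxy allylsilane side chain | O=C[C@H]1[C@](O)(C(C)C)CC[C@]1(C)[C@H](O[Si](C)(C)C(C)(C)C)C([Si](C)(C)C)C(C)=C
A6 | alternative 3 | 10α-(tert-butyldimethylsilyloxy)dauc-8-ene-4β,6α-diol | O[C@H]1CC(C)=C[C@@H](O[Si](C)(C)C(C)(C)C)[C@@]2(C)CC[C@@](O)(C(C)C)[C@H]12
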